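**Retrosynthetic overview**

- The target acid comes from its 2-(trimethylsilyl)ethyl ester, and that from an acyclic (6S)-tetraenone. Oxidising the C5 carbinol triggers an intramolecular [4+2] that forms C4–C5 and C3a–C7a (indene numbering) together, so the cyclohexene and the cyclopentanone close in the same flask; no ring exists before.
- Only chain C6 is set beforehand. Chain C4 is left stereorandom on purpose and equilibrates (vinylogous β-keto ester) while the cycloaddition runs.
- The tetraenol comes from a Horner–Wadsworth–Emmons olefination (C9=C10) of a C1–C9 enal with an α-ethyl cinnamylphosphonate.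
- The C1–C9 enal comes from a Kobayashi vinylogous Mukaiyama aldol (C5–C6) between two halves that both derive from (E)-2-ethylhex-2-enoic acid; C5 comes from trimethyl orthoformate.

Assumption: the facial sense of the Kobayashi aldol follows the accepted model for (E,E) silyl N,O-ketene acetals (attack anti to the i-Pr group), so the (S)-auxiliary is used.

**Route**

Step 1
Reactants: 1 (E)-2-ethylhex-2-enoic acid; 2 2-(trimethylsilyl)ethanol
Product: 3 2-(trimethylsilyl)ethyl (E)-2-ethylhex-2-enoate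
Conditions: DCC, DMAP (cat.), CH2Cl2, 0 °C → rt
Reagents that add atoms: none
Why: Steglich esterification of an unhindered enoic acid; the silylethyl ester is later removed by fluoride, without acid or hydroxide.

Step 2
Reactants: 3 2-(trimethylsilyl)ethyl (E)-2-ethylhex-2-enoate
Product: 6 2-(trimethylsilyl)ethyl (E)-2-ethyl-4-formylhex-2-enoate (racemic at C4), via silyl ketene acetal 4 (not isolated), via dimethyl acetal 5 (not isolated)
Conditions: LDA, DMPU, THF, −78 °C; TMSCl; then HC(OMe)3, TMSOTf (5 mol%), CH2Cl2, −78 °C; then aq. oxalic acid, THF, 0 °C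
Reagents that add atoms: trimethyl orthoformate COC(OC)OC; water O
Why: γ-Deprotonation and O-silylation give the dienoxysilane, which attacks the dimethoxycarbenium ion through its γ-carbon (vinylogous Mukaiyama reaction), and mild hydrolysis frees the aldehyde; C4 is left racemic because it is equilibrated in step 10.

Step 3
Reactants: 1 (E)-2-ethylhex-2-enoic acid; 7 (S)-4-isopropyloxazolidin-2-one
Product: 9 (S)-3-[(E)-2-ethylhex-2-enoyl]-4-isopropyloxazolidin-2-one, via mixed pivalic anhydride 8 (not isolated)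
Conditions: PivCl, Et3N, THF, −20 °C; then 7, LiCl, rt
Reagents that add atoms: none
Why: Mixed-anhydride N-acylation of the oxazolidinone (LiCl/Et3N protocol); no new stereocentre.

Step 4
Reactants: 9 (S)-3-[(E)-2-ethylhex-2-enoyl]-4-isopropyloxazolidin-2-one
Product: 10 (S)-3-[(1E,3E)-1-(tert-butyldimethylsilyloxy)-2-ethylhexa-1,3-dien-1-yl]-4-isopropyloxazolidin-2-one
Conditions: NaHMDS, THF, −78 °C; TBSCl
Reagents that add atoms: tert-butyldimethylsilyl chloride CC(C)(C)[Si](C)(C)Cl
Why: γ-Deprotonation of the α-substituted enoyl imide and O-silylation (Kobayashi protocol) give the (1E,3E) vinylketene silyl N,O-acetal as one isomer.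

Step 5
Reactants: 10 (S)-3-[(1E,3E)-1-(tert-butyldimethylsilyloxy)-2-ethylhexa-1,3-dien-1-yl]-4-isopropyloxazolidin-2-one; 6 2-(trimethylsilyl)ethyl (E)-2-ethyl-4-formylhex-2-enoate
Product: 11 2-(trimethylsilyl)ethyl (2E,5S,6S,7E)-2,4,6,8-tetraethyl-5-hydroxy-9-oxo-9-[(S)-4-isopropyl-2-oxooxazolidin-3-yl]nona-2,7-dienoate (C4 epimers)
Conditions: TiCl4 (1 equiv), CH2Cl2, −78 °C; then aq. NaHCO3
Reagents that add atoms: none
Why: Kobayashi vinylogous Mukaiyama aldol reaction: the TiCl4-bound aldehyde adds to the γ-carbon on the face opposite the i-Pr group of the perpendicular oxazolidinone, which fixes C6 as S with C5 anti, while C4 of the aldehyde stays a mixture.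

Step 6
Reactants: 11 (the imide from step 5)
Product: 12 2-(trimethylsilyl)ethyl (2E,5S,6S,7E)-2,4,6,8-tetraethyl-5,9-dihydroxynona-2,7-dienoate (C4 epimers)
Conditions: NaBH4, THF/H2O (4:1), 0 °C → rt
Reagents that add atoms: none
Why: Borohydride reductive cleavage of the activated N-acyl oxazolidinone gives the allylic alcohol and returns the auxiliary; the enoate ester is not reduced.

Step 7
Reactants: 12 (the diol from step 6)
Product: 13 2-(trimethylsilyl)ethyl (2E,5S,6S,7E)-2,4,6,8-tetraethyl-5-hydroxy-9-oxonona-2,7-dienoate (C4 epimers)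
Conditions: MnO2, CH2Cl2, rt
Reagents that add atoms: none
Why: MnO2 oxidises only the primary allylic alcohol; the homoallylic C5 carbinol is untouched.

Step 8
Reactants: 14 diethyl [(E)-3-phenylprop-2-en-1-yl]phosphonate
Product: 15 diethyl [(E)-1-phenylpent-1-en-3-yl]phosphonate (racemic)
Conditions: n-BuLi, THF, −78 °C; EtI, −78 → 0 °C
Reagents that add atoms: iodoethane CCI
Why: α-Lithiation and α-alkylation of the allylic phosphonate; its stereocentre is lost in step 9.

Step 9
Reactants: 13 (the enal from step 7); 15 diethyl [(E)-1-phenylpent-1-en-3-yl]phosphonate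
Product: 16 2-(trimethylsilyl)ethyl (2E,5S,6S,7E,9E,11E)-2,4,6,8,10-pentaethyl-5-hydroxy-12-phenyldodeca-2,7,9,11-tetraenoate (C4 epimers)
Conditions: 15, KHMDS (2.2 equiv each), THF, −78 °C; add 13; → rt
Reagents that add atoms: none
Why: Horner–Wadsworth–Emmons olefination; the anion-stabilising styryl group ends trans to the aldehyde chain, giving the (9E) trisubstituted alkene, and C6 (γ to the enal, not α to a carbonyl) keeps its configuration.

Step 10
Reactants: 16 (the tetraenol from step 9)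
Product: 18 2-(trimethylsilyl)ethyl (1S,3S,3aR,4R,5S,7aR)-1,3,4,5,7-pentaethyl-2-oxo-5-[(E)-2-phenylethenyl]-2,3,3a,4,5,7a-hexahydro-1H-indene-4-carboxylate, via tetraenone 17 (not isolated)
Conditions: DMP, CH2Cl2, 0 °C → rt; aq. NaHCO3/Na2S2O3 wash; then Et3N (0.2 equiv), PhMe, 45 °C
Reagents that add atoms: none
Why: Dess–Martin oxidation then type-1 intramolecular Diels–Alder reaction: the (6S) centre keeps its H in the diene plane (A1,3 strain) so the dienophile adds to one diene face through the ester-endo, trans-fused transition state (this sets C3a, C4, C5 and C7a), while chain C4 epimerises under Et3N faster than the mismatched epimer cyclises, so both epimers converge and C1/C3 end all-trans.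

Step 11
Reactants: 18 (the bicyclic ester from step 10)
Product: 19 (1S,3S,3aR,4R,5S,7aR)-1,3,4,5,7-pentaethyl-2-oxo-5-[(E)-2-phenylethenyl]-2,3,3a,4,5,7a-hexahydro-1H-indene-4-carboxylic acid
Conditions: TBAF, THF, 0 °C → rt; aq. NH4Cl
Reagents that add atoms: none
Why: Fluoride attacks silicon and the ester fragments (ethylene + Me3SiF), so the neopentyl-type quaternary ester is cleaved without strong acid, which could lactonise the γ,δ-unsaturated acid.

**Compound list**

1 | (E)-2-ethylhex-2-enoic acid | CCC/C=C(\CC)C(=O)O | starting material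
2 | 2-(trimethylsilyl)ethanol | C[Si](C)(C)CCO | starting material
3 | 2-(trimethylsilyl)ethyl (E)-2-ethylhex-2-enoate | CCC/C=C(\CC)C(=O)OCC[Si](C)(C)C | intermediate
4 | (3E)-2-ethyl-1-[2-(trimethylsilyl)ethoxy]-1-(trimethylsilyloxy)hexa-1,3-diene | CC/C=C/C(CC)=C(OCC[Si](C)(C)C)O[Si](C)(C)C | intermediate
5 | 2-(trimethylsilyl)ethyl (E)-4-(dimethoxymethyl)-2-ethylhex-2-enoate (racemic) | CCC(C(OC)OC)/C=C(\CC)C(=O)OCC[Si](C)(C)C | intermediate
6 | 2-(trimethylsilyl)ethyl (E)-2-ethyl-4-formylhex-2-enoate (racemic) | CCC(C=O)/C=C(\CC)C(=O)OCC[Si](C)(C)C | intermediate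
7 | (S)-4-isopropyloxazolidin-2-one | CC(C)[C@H]1COC(=O)N1 | starting material
8 | (E)-2-ethylhex-2-enoic pivalic anhydride | CCC/C=C(\CC)C(=O)OC(=O)C(C)(C)C | intermediate
9 | (S)-3-[(E)-2-ethylhex-2-enoyl]-4-isopropyloxazolidin-2-one | CCC/C=C(\CC)C(=O)N1C(=O)OC[C@@H]1C(C)C | intermediate
10 | (S)-3-[(1E,3E)-1-(tert-butyldimethylsilyloxy)-2-ethylhexa-1,3-dien-1-yl]-4-isopropyloxazolidin-2-one | CC/C(=C(\O[Si](C)(C)C(C)(C)C)N1C(=O)OC[C@@H]1C(C)C)/C=C/CC | intermediate
11 | 2-(trimethylsilyl)ethyl (2E,5S,6S,7E)-2,4,6,8-tetraethyl-5-hydroxy-9-oxo-9-[(S)-4-isopropyl-2-oxooxazolidin-3-yl]nona-2,7-dienoate (C4 epimers) | C[Si](C)(C)CCOC(=O)/C(CC)=C/C(CC)[C@@H](O)[C@@H](CC)/C=C(\CC)C(=O)N1C(=O)OC[C@@H]1C(C)C | intermediate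
12 | 2-(trimethylsilyl)ethyl (2E,5S,6S,7E)-2,4,6,8-tetraethyl-5,9-dihydroxynona-2,7-dienoate (C4 epimers) | C[Si](C)(C)CCOC(=O)/C(CC)=C/C(CC)[C@@H](O)[C@@H](CC)/C=C(\CC)CO | intermediate
13 | 2-(trimethylsilyl)ethyl (2E,5S,6S,7E)-2,4,6,8-tetraethyl-5-hydroxy-9-oxonona-2,7-dienoate (C4 epimers) | C[Si](C)(C)CCOC(=O)/C(CC)=C/C(CC)[C@@H](O)[C@@H](CC)/C=C(\CC)C=O | intermediate
14 | diethyl [(E)-3-phenylprop-2-en-1-yl]phosphonate (diethyl cinnamylphosphonate) | CCOP(=O)(OCC)C/C=C/c1ccccc1 | starting material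
15 | diethyl [(E)-1-phenylpent-1-en-3-yl]phosphonate (racemic) | CCOP(=O)(OCC)C(CC)/C=C/c1ccccc1 | intermediate
16 | 2-(trimethylsilyl)ethyl (2E,5S,6S,7E,9E,11E)-2,4,6,8,10-pentaethyl-5-hydroxy-12-phenyldodeca-2,7,9,11-tetraenoate (C4 epimers) | C[Si](C)(C)CCOC(=O)/C(CC)=C/C(CC)[C@@H](O)[C@@H](CC)/C=C(\CC)/C=C(\CC)/C=C/c1ccccc1 | intermediate
17 | 2-(trimethylsilyl)ethyl (2E,6S,7E,9E,11E)-2,4,6,8,10-pentaethyl-5-oxo-12-phenyldodeca-2,7,9,11-tetraenoate (C4 epimers) | C[Si](C)(C)CCOC(=O)/C(CC)=C/C(CC)C(=O)[C@@H](CC)/C=C(\CC)/C=C(\CC)/C=C/c1ccccc1 | intermediate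
18 | 2-(trimethylsilyl)ethyl (1S,3S,3aR,4R,5S,7aR)-1,3,4,5,7-pentaethyl-2-oxo-5-[(E)-2-phenylethenyl]-2,3,3a,4,5,7a-hexahydro-1H-indene-4-carboxylate | CCC1=C[C@@](/C=C/c2ccccc2)(CC)[C@](CC)(C(=O)OCC[Si](C)(C)C)[C@@H]2[C@@H]1[C@H](CC)C(=O)[C@H]2CC | intermediate
19 | (1S,3S,3aR,4R,5S,7aR)-1,3,4,5,7-pentaethyl-2-oxo-5-[(E)-2-phenylethenyl]-2,3,3a,4,5,7a-hexahydro-1H-indene-4-carboxylic acid | CCC1=C[C@@](/C=C/c2ccccc2)(CC)[C@](CC)(C(=O)O)[C@@H]2[C@@H]1[C@H](CC)C(=O)[C@H]2CC | target

**Step count**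

Total steps: 11. Longest linear sequence: 8 steps (1 → 3 → 6 → 11 → 12 → 13 → 16 → 18 → 19; the branch 1 → 9 → 10 → 11 is equally long).

**Steps most likely to fail**

Step 10 (oxidation and convergent cycloaddition). The risks are that the mismatched C4 epimer of 17 closes to a cis-fused adduct before it epimerises, or that Et3N moves a β,γ-double bond into conjugation and erodes C6. The fallback sets out from 16 and drops the amine. TBAF removes the still-unhindered ester to give (2E,5S,6S,7E,9E,11E)-2,4,6,8,10-pentaethyl-5-hydroxy-12-phenyldodeca-2,7,9,11-tetraenoic acid F1. Dess–Martin oxidation then gives the keto acid (2E,6S,7E,9E,11E)-2,4,6,8,10-pentaethyl-5-oxo-12-phenyldodeca-2,7,9,11-tetraenoic acid F2. F2 is not isolated; it cyclises as the free acid in toluene at 40–60 °C, with its own carboxyl group catalysing enolisation at C4. This fallback comes back to the route at 19.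

Step 5 (Kobayashi aldol). The risks are enolisation or conjugation of the α-branched β,γ-unsaturated aldehyde 6 under TiCl4, loss of the silylethyl ester, and the facial sense of attack.

Step 9 (olefination with the α-branched allylic phosphonate). The risks are an E/Z mixture at C9=C10, γ-attack of the delocalised anion, and retro-vinylogous aldol of the C5 alkoxide. The fallback sets out from 13 and builds the triene in two carbonyl olefinations. Wittig reaction with 2-(triphenylphosphoranylidene)butanal (toluene, 90 °C) gives 2-(trimethylsilyl)ethyl (2E,5S,6S,7E,9E)-2,4,6,8,10-pentaethyl-5-hydroxy-11-oxoundeca-2,7,9-trienoate F3. Horner–Wadsworth–Emmons reaction of F3 with diethyl benzylphosphonate/NaHMDS then installs the (E)-styryl end and comes back to the route at 16.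

**Further compounds**

F1 | step 10 | (2E,5S,6S,7E,9E,11E)-2,4,6,8,10-pentaethyl-5-hydroxy-12-phenyldodeca-2,7,9,11-tetraenoic acid (C4 epimers) | OC(=O)/C(CC)=C/C(CC)[C@@H](O)[C@@H](CC)/C=C(\CC)/C=C(\CC)/C=C/c1ccccc1
F2 | step 10 | (2E,6S,7E,9E,11E)-2,4,6,8,10-pentaethyl-5-oxo-12-phenyldodeca-2,7,9,11-tetraenoic acid (C4 epimers) | OC(=O)/C(CC)=C/C(CC)C(=O)[C@@H](CC)/C=C(\CC)/C=C(\CC)/C=C/c1ccccc1
F3 | step 9 | 2-(trimethylsilyl)ethyl (2E,5S,6S,7E,9E)-2,4,6,8,10-pentaethyl-5-hydroxy-11-oxoundeca-2,7,9-trienoate (C4 epimers) | C[Si](C)(C)CCOC(=O)/C(CC)=C/C(CC)[C@@H](O)[C@@H](CC)/C=C(\CC)/C=C(\CC)C=O
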